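## Retrosynthetic overview

1. The strategy rests on the enol-ether bridge C10–O–C3, that is, the 3(2H)-furanone ring (O, C10, C1, C2, C3) lying across the ten-membered carbocycle C1–C10. This bridge is the dehydrated transannular hemiketal of a cyclodec-4-ene-1,3-dione that carries a tertiary hydroxyl at C10.
2. Last disconnections: the C6–O ester (Yamaguchi, with (2R,3R)-epoxyangelic acid made from angelic acid by Sharpless epoxidation), then the O–C3 bond (acid-catalysed transannular cyclodehydration of the C10-hydroxy-1,3-diketone, with C6 held as a triisopropylsilyl ether).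
3. Ten-membered ring: C1–C2 bond by an intramolecular boron aldol between the C2 methyl of a (Z)-methyl enone and a C1 aldehyde that has no α-hydrogen, then oxidation to the 1,3-diketone.
4. Acyclic part: C7, C8 and the γ-lactone by an Evans syn-aldol/lactonisation of a succinate imide with a C8 aldehyde whose C10 centre comes from (S)-2-methylglycidol. C6 comes from acylation of a thioester with a Z-alkenylcuprate (C2–C5 unit) followed by Felkin–Anh reduction, and C13 from Mannich methylenation.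
5. Order of ring formation: γ-lactone (step 6), ten-membered carbocycle (step 16), furanone bridge (step 19).

Key step: step 19

Remark: germacrane numbering is used (ring C1–C10; C11, C12, C13 = lactone α-carbon, carbonyl, methylene; C14 on C10, C15 on C4); 25 is expected as a pair of C1 epimers and 27 may rest partly as its enol or transannular hemiketal, and all of these converge in the following step.

## Route

Step 1
Reactants: 1 (S)-(2-methyloxiran-2-yl)methanol [(S)-2-methylglycidol]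
Product: 2 (R)-2-{[(4-methoxybenzyl)oxy]methyl}-2-methyloxirane
Conditions: NaH, 4-methoxybenzyl chloride, Bu4NI (cat.), THF/DMF, 0 °C to rt
Reagents that add atoms: 4-methoxybenzyl chloride, COc1ccc(CCl)cc1
Why: Williamson etherification of the primary alkoxide, which does not touch the quaternary carbon that becomes C10 (its descriptor changes from S to R only through CIP ranking, and a Payne shift of this alkoxide would be degenerate).

Step 2
Reactants: 2 (R)-2-{[(4-methoxybenzyl)oxy]methyl}-2-methyloxirane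
Product: 3 (R)-1-[(4-methoxybenzyl)oxy]-2-methylpent-4-en-2-ol
Conditions: CH2=CHMgBr, CuI (10 mol%), THF, −30 to 0 °C
Reagents that add atoms: vinylmagnesium bromide, C=C[Mg]Br
Why: Copper-catalysed Grignard opening of the 2,2-disubstituted epoxide at its unhindered CH2 (SN2), which leaves the tertiary carbinol centre (C10) intact and brings in C8 as a masked aldehyde.

Step 3
Reactants: 3 (R)-1-[(4-methoxybenzyl)oxy]-2-methylpent-4-en-2-ol
Product: 4 (R)-triethyl({1-[(4-methoxybenzyl)oxy]-2-methylpent-4-en-2-yl}oxy)silane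
Conditions: Et3SiOTf, 2,6-lutidine, CH2Cl2, −78 to 0 °C
Reagents that add atoms: triethylsilyl triflate, CC[Si](CC)(CC)OS(=O)(=O)C(F)(F)F
Why: Silyl ether formation with the reactive silyl triflate, needed for the hindered tertiary alcohol, with no stereocentre affected.

Step 4
Reactants: 4 (R)-triethyl({1-[(4-methoxybenzyl)oxy]-2-methylpent-4-en-2-yl}oxy)silane
Product: 5 (R)-4-[(4-methoxybenzyl)oxy]-3-methyl-3-[(triethylsilyl)oxy]butanal
Conditions: OsO4 (2 mol%), NaIO4, 2,6-lutidine, dioxane/H2O, rt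
Reagents that add atoms: sodium periodate, [Na+].[O-]I(=O)(=O)=O (its oxygen reaches C8 through OsO4)
Why: Lemieux–Johnson oxidative cleavage (dihydroxylation, then periodate glycol cleavage) of the terminal alkene to the C8 aldehyde, with lutidine buffering to keep the silyl and benzyl-type ethers intact.

Step 5
Reactants: 6 (R)-4-benzyloxazolidin-2-one; 7 methyl 4-chloro-4-oxobutanoate
Product: 8 methyl 4-[(R)-4-benzyl-2-oxooxazolidin-3-yl]-4-oxobutanoate
Conditions: n-BuLi, THF, −78 °C; then 7, −78 to 0 °C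
Reagents that add atoms: none
Why: N-acylation of the lithiated oxazolidinone by the acid chloride, which is far more electrophilic than the methyl ester at low temperature.

Step 6
Reactants: 8 methyl 4-[(R)-4-benzyl-2-oxooxazolidin-3-yl]-4-oxobutanoate; 5 (R)-4-[(4-methoxybenzyl)oxy]-3-methyl-3-[(triethylsilyl)oxy]butanal
Product: 10 (R)-4-benzyl-3-[(2S,3R)-2-{(R)-3-[(4-methoxybenzyl)oxy]-2-methyl-2-[(triethylsilyl)oxy]propyl}-5-oxotetrahydrofuran-3-carbonyl]oxazolidin-2-one, via aldol adduct 9 (not isolated)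
Conditions: 8, Bu2BOTf, iPr2NEt, CH2Cl2, −78 to 0 °C; 5, −78 to 0 °C; pH 7 buffer, MeOH, H2O2, 0 °C; then PPTS (cat.), CH2Cl2, rt
Reagents that add atoms: none
Why: Evans syn-aldol through the Z-configured boron enolate of the imide (the more acidic α-position) and a chair Zimmerman–Traxler transition state, in which the (R)-benzyl auxiliary directs the aldehyde to the enolate face that gives 7R and 8S (target numbering), after which the C8 hydroxyl lactonises onto the methyl ester to give the trans-disubstituted γ-lactone.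

Step 7
Reactants: 10 (R)-4-benzyl-3-[(2S,3R)-2-{(R)-3-[(4-methoxybenzyl)oxy]-2-methyl-2-[(triethylsilyl)oxy]propyl}-5-oxotetrahydrofuran-3-carbonyl]oxazolidin-2-one
Product: 11 S-ethyl (2S,3R)-2-{(R)-3-[(4-methoxybenzyl)oxy]-2-methyl-2-[(triethylsilyl)oxy]propyl}-5-oxotetrahydrofuran-3-carbothioate
Conditions: EtSH, n-BuLi, THF, 0 °C
Reagents that add atoms: ethanethiol (used as its lithium salt), CCS
Why: Acyl transfer from the imide to the thiolate (exocyclic cleavage of the N-acyl oxazolidinone), which spares the lactone because thiolate opening of a γ-lactone reverts, and which leaves C7 in its more stable trans arrangement.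

Step 8
Reactants: 12 (S)-but-3-yn-2-ol
Product: 13 (S,Z)-4-iodo-3-methylbut-3-en-2-ol
Conditions: MeMgBr (3 equiv), CuI (15 mol%), Et2O/THF, −20 °C to rt; then I2, −20 to 0 °C
Reagents that add atoms: methylmagnesium bromide, C[Mg]Br; iodine, II
Why: Copper-catalysed, alkoxide-directed anti-carbomagnesiation of the propargylic alcohol puts the methyl group (C15) on the internal carbon and magnesium on the terminal carbon cis to the carbinol carbon (five-membered magnesium chelate), and iodinolysis with retention gives the Z-iodide without touching the carbinol centre.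

Step 9
Reactants: 13 (S,Z)-4-iodo-3-methylbut-3-en-2-ol
Product: 14 1-({[(S,Z)-4-iodo-3-methylbut-3-en-2-yl]oxy}methyl)-4-methoxybenzene
Conditions: NaH, 4-methoxybenzyl chloride, Bu4NI (cat.), DMF, 0 °C to rt
Reagents that add atoms: 4-methoxybenzyl chloride, COc1ccc(CCl)cc1
Why: Williamson etherification of the secondary alkoxide; the vinyl iodide has no β-hydrogen for elimination and the carbinol centre is an auxiliary one that is oxidised away in step 15.

Step 10
Reactants: 11 S-ethyl (2S,3R)-2-{(R)-3-[(4-methoxybenzyl)oxy]-2-methyl-2-[(triethylsilyl)oxy]propyl}-5-oxotetrahydrofuran-3-carbothioate; 14 1-({[(S,Z)-4-iodo-3-methylbut-3-en-2-yl]oxy}methyl)-4-methoxybenzene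
Product: 17 (4R,5S)-5-{(R)-3-[(4-methoxybenzyl)oxy]-2-methyl-2-[(triethylsilyl)oxy]propyl}-4-[(S,Z)-4-[(4-methoxybenzyl)oxy]-3-methylpent-2-enoyl]dihydrofuran-2(3H)-one, via alkenyllithium 15 (not isolated), via lithium dialkenylcuprate 16 (not isolated)
Conditions: 14 (2.4 equiv), t-BuLi (4.8 equiv), Et2O, −78 °C; CuI (1.2 equiv), −78 to −40 °C; then 11, THF, −78 °C; aq. NH4Cl
Reagents that add atoms: none
Why: Ketone synthesis by acylation of an alkenylcuprate with a thioester (iodine–lithium exchange and transmetalation to copper both with retention of the Z geometry, acyl substitution that stops at the ketone and does not touch the lactone), with no new stereocentre and a cold quench to keep the Z-enone from isomerising.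

Step 11
Reactants: 17 (4R,5S)-5-{(R)-3-[(4-methoxybenzyl)oxy]-2-methyl-2-[(triethylsilyl)oxy]propyl}-4-[(S,Z)-4-[(4-methoxybenzyl)oxy]-3-methylpent-2-enoyl]dihydrofuran-2(3H)-one
Product: 18 (4S,5S)-4-[(1S,2Z,4S)-1-hydroxy-4-[(4-methoxybenzyl)oxy]-3-methylpent-2-en-1-yl]-5-{(R)-3-[(4-methoxybenzyl)oxy]-2-methyl-2-[(triethylsilyl)oxy]propyl}dihydrofuran-2(3H)-one (ring C4 is the 7R carbon of the target; its descriptor changes by CIP ranking only)
Conditions: LiBH(s-Bu)3, THF, −78 °C; aq. NH4Cl at −78 °C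
Reagents that add atoms: none
Why: Felkin–Anh 1,2-reduction of the β,β-disubstituted enone by a bulky borohydride, in which the hydride should enter anti to the C7–C8 bond and past the C7 hydrogen to give the 6S carbinol, and the cold quench keeps the new alkoxide from attacking the lactone.

Step 12
Reactants: 18 (4S,5S)-4-[(1S,2Z,4S)-1-hydroxy-4-[(4-methoxybenzyl)oxy]-3-methylpent-2-en-1-yl]-5-{(R)-3-[(4-methoxybenzyl)oxy]-2-methyl-2-[(triethylsilyl)oxy]propyl}dihydrofuran-2(3H)-one
Product: 19 (4R,5S)-4-[(1S,2Z,4S)-4-[(4-methoxybenzyl)oxy]-3-methyl-1-[(triisopropylsilyl)oxy]pent-2-en-1-yl]-5-{(R)-3-[(4-methoxybenzyl)oxy]-2-methyl-2-[(triethylsilyl)oxy]propyl}dihydrofuran-2(3H)-one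
Conditions: iPr3SiOTf, 2,6-lutidine, CH2Cl2, 0 °C to rt
Reagents that add atoms: triisopropylsilyl triflate, CC(C)[Si](C(C)C)(C(C)C)OS(=O)(=O)C(F)(F)F
Why: Silyl ether formation on the hindered allylic alcohol with the silyl triflate; the bulky silyl group is chosen so that the C10 triethylsilyl ether can later be removed and the acid step run without exposing O6, and capping O6 also removes the risk of translactonisation.

Step 13
Reactants: 19 (4R,5S)-4-[(1S,2Z,4S)-4-[(4-methoxybenzyl)oxy]-3-methyl-1-[(triisopropylsilyl)oxy]pent-2-en-1-yl]-5-{(R)-3-[(4-methoxybenzyl)oxy]-2-methyl-2-[(triethylsilyl)oxy]propyl}dihydrofuran-2(3H)-one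
Product: 22 (4R,5S)-4-[(1S,2Z,4S)-4-[(4-methoxybenzyl)oxy]-3-methyl-1-[(triisopropylsilyl)oxy]pent-2-en-1-yl]-5-{(R)-3-[(4-methoxybenzyl)oxy]-2-methyl-2-[(triethylsilyl)oxy]propyl}-3-methylidenedihydrofuran-2(3H)-one, via Mannich base 20 (not isolated), via ammonium iodide 21 (not isolated)
Conditions: LiN(SiMe3)2, THF, −78 °C; CH2=NMe2 I (Eschenmoser's salt), −78 °C to rt; MeI, MeOH, rt; aq. NaHCO3, CH2Cl2, rt
Reagents that add atoms: N,N-dimethylmethyleneiminium iodide (Eschenmoser's salt), C[N+](C)=C.[I-]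
Why: Mannich methylenation of the lactone, the only carbonyl group present: the C11 lithium enolate is aminomethylated, and N-methylation followed by E1cB loss of trimethylamine gives the exocyclic C11=C13 alkene, while C7 has no way to epimerise.

Step 14
Reactants: 22 (4R,5S)-4-[(1S,2Z,4S)-4-[(4-methoxybenzyl)oxy]-3-methyl-1-[(triisopropylsilyl)oxy]pent-2-en-1-yl]-5-{(R)-3-[(4-methoxybenzyl)oxy]-2-methyl-2-[(triethylsilyl)oxy]propyl}-3-methylidenedihydrofuran-2(3H)-one
Product: 23 (4R,5S)-4-[(1S,2Z,4S)-4-hydroxy-3-methyl-1-[(triisopropylsilyl)oxy]pent-2-en-1-yl]-5-{(R)-3-hydroxy-2-methyl-2-[(triethylsilyl)oxy]propyl}-3-methylidenedihydrofuran-2(3H)-one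
Conditions: DDQ (2.6 equiv), CH2Cl2/pH 7 buffer, 0 °C to rt
Reagents that add atoms: none
Why: Oxidative cleavage of both 4-methoxybenzyl ethers by DDQ (hydride abstraction to the oxocarbenium ion, then hydrolysis in the buffered two-phase medium), which leaves the silyl ethers and the alkenes untouched.

Step 15
Reactants: 23 (4R,5S)-4-[(1S,2Z,4S)-4-hydroxy-3-methyl-1-[(triisopropylsilyl)oxy]pent-2-en-1-yl]-5-{(R)-3-hydroxy-2-methyl-2-[(triethylsilyl)oxy]propyl}-3-methylidenedihydrofuran-2(3H)-one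
Product: 24 (R)-2-methyl-3-{(2S,3R)-4-methylidene-3-[(1S,2Z)-3-methyl-4-oxo-1-[(triisopropylsilyl)oxy]pent-2-en-1-yl]-5-oxotetrahydrofuran-2-yl}-2-[(triethylsilyl)oxy]propanal
Conditions: Dess–Martin periodinane (3 equiv), NaHCO3, CH2Cl2, 0 °C to rt
Reagents that add atoms: none
Why: Dess–Martin oxidation of the primary alcohol to the C1 aldehyde and of the allylic alcohol to the C3 methyl ketone in one operation, in a buffered non-basic medium that should preserve the Z C4=C5 geometry and that removes the auxiliary C3 stereocentre.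

Step 16
Reactants: 24 (R)-2-methyl-3-{(2S,3R)-4-methylidene-3-[(1S,2Z)-3-methyl-4-oxo-1-[(triisopropylsilyl)oxy]pent-2-en-1-yl]-5-oxotetrahydrofuran-2-yl}-2-[(triethylsilyl)oxy]propanal
Product: 25 (4Z,6S,7R,8S,10R)-1-hydroxy-3-oxo-10-[(triethylsilyl)oxy]-6-[(triisopropylsilyl)oxy]germacra-4,11(13)-dien-12,8-olide (C1 epimers)
Conditions: Bu2BOTf (3 equiv), iPr2NEt (4 equiv), CH2Cl2, −78 °C; 24 added by syringe pump (final ca. 1 mM), −78 to −20 °C; pH 7 buffer, MeOH, H2O2, 0 °C
Reagents that add atoms: none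
Why: Intramolecular boron aldol, in which soft enolisation occurs at the C2 methyl of the enone (the only readily enolisable site, since C11 is now sp2 and the C1 aldehyde has no α-hydrogen) and a chair Zimmerman–Traxler addition under pseudo-high dilution closes the C1–C2 bond irreversibly as the boron aldolate; the new C1 carbinol is not controlled and is removed in step 17.

Step 17
Reactants: 25 (4Z,6S,7R,8S,10R)-1-hydroxy-3-oxo-10-[(triethylsilyl)oxy]-6-[(triisopropylsilyl)oxy]germacra-4,11(13)-dien-12,8-olide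
Product: 26 (4Z,6S,7R,8S,10R)-1,3-dioxo-10-[(triethylsilyl)oxy]-6-[(triisopropylsilyl)oxy]germacra-4,11(13)-dien-12,8-olide
Conditions: Dess–Martin periodinane (1.5 equiv), NaHCO3, CH2Cl2, rt
Reagents that add atoms: none
Why: Dess–Martin oxidation of the β-hydroxy ketone to the 1,3-diketone, which erases the C1 centre, with a limited charge of oxidant so that C2 is not oxidised further.

Step 18
Reactants: 26 (4Z,6S,7R,8S,10R)-1,3-dioxo-10-[(triethylsilyl)oxy]-6-[(triisopropylsilyl)oxy]germacra-4,11(13)-dien-12,8-olide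
Product: 27 (4Z,6S,7R,8S,10R)-10-hydroxy-1,3-dioxo-6-[(triisopropylsilyl)oxy]germacra-4,11(13)-dien-12,8-olide
Conditions: HF·pyridine, pyridine, THF, 0 °C
Reagents that add atoms: none
Why: Fluoride-driven cleavage of the triethylsilyl ether, selective because the triisopropylsilyl ether at C6 is far less labile, which sets the C10 hydroxyl free next to the diketone.

Step 19
Reactants: 27 (4Z,6S,7R,8S,10R)-10-hydroxy-1,3-dioxo-6-[(triisopropylsilyl)oxy]germacra-4,11(13)-dien-12,8-olide
Product: 28 (4Z,6S,7R,8S,10R)-3,10-epoxy-1-oxo-6-[(triisopropylsilyl)oxy]germacra-2,4,11(13)-trien-12,8-olide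
Conditions: p-TsOH·H2O (10 mol%), toluene, rt to 45 °C
Reagents that add atoms: none
Why: Protonation of the C3 carbonyl lets the tertiary C10 hydroxyl add across the ring to C3, and the hemiketal then ionises to the oxocarbenium ion and loses a C2 proton, which the C1 ketone makes acidic, to give the C2=C3 vinylogous ester. The closest known reaction type is the acid-catalysed cyclodehydration of α'-hydroxy-1,3-diketones to 3(2H)-furanones, run here in transannular mode. The one ring closed (O, C10, C1, C2, C3) forms 5-exo-trig, with the new O–C3 bond bridging the ten-membered carbocycle. No stereocentre is created, and C10 keeps its configuration because its C–O bond is never broken (the oxygen lost as water is the former C3 carbonyl oxygen). The step needs chemoselectivity for the C10 hydroxyl over O6, which the acid-stable triisopropylsilyl ether secures, and it has only one possible regiochemistry because the C10 hydroxyl can reach no carbonyl other than C3 in a five-membered mode. The ring Z C4=C5 alkene holds C3 near C10, and the bridged product has the ring system of the natural skeleton, so it should not be unduly strained.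

Step 20
Reactants: 28 (4Z,6S,7R,8S,10R)-3,10-epoxy-1-oxo-6-[(triisopropylsilyl)oxy]germacra-2,4,11(13)-trien-12,8-olide
Product: 29 (4Z,6S,7S,8S,10R)-3,10-epoxy-6-hydroxy-1-oxogermacra-2,4,11(13)-trien-12,8-olide (7S by CIP ranking only; same spatial arrangement as 7R in 28)
Conditions: HF·pyridine, THF, 0 °C to rt
Reagents that add atoms: none
Why: Desilylation by HF, whose acidic and weakly nucleophilic medium should spare the α-methylene lactone and the vinylogous ester and should not promote migration of the lactone to O6.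

Step 21
Reactants: 30 angelic acid [(Z)-2-methylbut-2-enoic acid]
Product: 31 (Z)-2-methylbut-2-en-1-ol
Conditions: LiAlH4, Et2O, 0 °C
Reagents that add atoms: none
Why: Hydride reduction of the carboxylic acid to the allylic alcohol (1,2-reduction), with the Z double bond retained.

Step 22
Reactants: 31 (Z)-2-methylbut-2-en-1-ol
Product: 32 [(2S,3R)-2,3-dimethyloxiran-2-yl]methanol
Conditions: Ti(OiPr)4, L-(+)-diethyl tartrate, t-BuOOH, 4 Å molecular sieves, CH2Cl2, −20 °C
Reagents that add atoms: tert-butyl hydroperoxide, CC(C)(C)OO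
Why: Sharpless asymmetric epoxidation, in which the L-(+)-tartrate titanium complex delivers the peroxide oxygen to the alkene face that gives the (2S,3R)-epoxy alcohol, and the cis relationship of CH2OH and the C3 methyl is carried over from the Z alkene.

Step 23
Reactants: 32 [(2S,3R)-2,3-dimethyloxiran-2-yl]methanol
Product: 33 (2R,3R)-2,3-dimethyloxirane-2-carboxylic acid [(2R,3R)-epoxyangelic acid]
Conditions: RuCl3·xH2O (2 mol%), NaIO4, MeCN/EtOAc/H2O, 0 °C to rt
Reagents that add atoms: water, O (the carboxyl OH oxygen, through the aldehyde hydrate)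
Why: RuO4-catalysed oxidation of the primary alcohol to the acid, which does not touch the epoxide or its two stereocentres (C2 becomes R by CIP ranking only).

Step 24
Reactants: 29 (4Z,6S,7S,8S,10R)-3,10-epoxy-6-hydroxy-1-oxogermacra-2,4,11(13)-trien-12,8-olide; 33 (2R,3R)-2,3-dimethyloxirane-2-carboxylic acid
Product: 35 target CNP0258430.3 [(4Z,6S,7R,8S,10R)-6-{[(2R,3R)-2,3-dimethyloxirane-2-carbonyl]oxy}-3,10-epoxy-1-oxogermacra-2,4,11(13)-trien-12,8-olide], via mixed anhydride 34 (not isolated)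
Conditions: 33, 2,4,6-trichlorobenzoyl chloride, Et3N, toluene, rt; then 29, DMAP, toluene, rt
Reagents that add atoms: none
Why: Yamaguchi esterification, in which the mixed anhydride acylates DMAP at the less hindered epoxy-acyl carbonyl and the acylpyridinium ion esterifies the hindered allylic C6 hydroxyl with retention at C6 and at both epoxide carbons.

## Compound list

1 | (S)-(2-methyloxiran-2-yl)methanol | C[C@]1(CO)CO1 | starting material
2 | (R)-2-{[(4-methoxybenzyl)oxy]methyl}-2-methyloxirane | C[C@]1(COCc2ccc(OC)cc2)CO1 | intermediate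
3 | (R)-1-[(4-methoxybenzyl)oxy]-2-methylpent-4-en-2-ol | C=CC[C@@](C)(O)COCc1ccc(OC)cc1 | intermediate
4 | (R)-triethyl({1-[(4-methoxybenzyl)oxy]-2-methylpent-4-en-2-yl}oxy)silane | C=CC[C@@](C)(O[Si](CC)(CC)CC)COCc1ccc(OC)cc1 | intermediate
5 | (R)-4-[(4-methoxybenzyl)oxy]-3-methyl-3-[(triethylsilyl)oxy]butanal | O=CC[C@@](C)(O[Si](CC)(CC)CC)COCc1ccc(OC)cc1 | intermediate
6 | (R)-4-benzyloxazolidin-2-one | O=C1N[C@H](Cc2ccccc2)CO1 | starting material
7 | methyl 4-chloro-4-oxobutanoate | COC(=O)CCC(Cl)=O | starting material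
8 | methyl 4-[(R)-4-benzyl-2-oxooxazolidin-3-yl]-4-oxobutanoate | COC(=O)CCC(=O)N1[C@H](Cc2ccccc2)COC1=O | intermediate
9 | methyl (3R,4S,6R)-3-[(R)-4-benzyl-2-oxooxazolidine-3-carbonyl]-4-hydroxy-7-[(4-methoxybenzyl)oxy]-6-methyl-6-[(triethylsilyl)oxy]heptanoate (aldol adduct, not isolated) | COC(=O)C[C@@H](C(=O)N1[C@H](Cc2ccccc2)COC1=O)[C@@H](O)C[C@@](C)(O[Si](CC)(CC)CC)COCc1ccc(OC)cc1 | intermediate
10 | (R)-4-benzyl-3-[(2S,3R)-2-{(R)-3-[(4-methoxybenzyl)oxy]-2-methyl-2-[(triethylsilyl)oxy]propyl}-5-oxotetrahydrofuran-3-carbonyl]oxazolidin-2-one | O=C1C[C@@H](C(=O)N2[C@H](Cc3ccccc3)COC2=O)[C@H](C[C@@](C)(O[Si](CC)(CC)CC)COCc2ccc(OC)cc2)O1 | intermediate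
11 | S-ethyl (2S,3R)-2-{(R)-3-[(4-methoxybenzyl)oxy]-2-methyl-2-[(triethylsilyl)oxy]propyl}-5-oxotetrahydrofuran-3-carbothioate | O=C1C[C@@H](C(=O)SCC)[C@H](C[C@@](C)(O[Si](CC)(CC)CC)COCc2ccc(OC)cc2)O1 | intermediate
12 | (S)-but-3-yn-2-ol | C[C@H](O)C#C | starting material
13 | (S,Z)-4-iodo-3-methylbut-3-en-2-ol | C[C@H](O)/C(C)=C\I | intermediate
14 | 1-({[(S,Z)-4-iodo-3-methylbut-3-en-2-yl]oxy}methyl)-4-methoxybenzene | C[C@H](OCc1ccc(OC)cc1)/C(C)=C\I | intermediate
15 | [(S,Z)-3-[(4-methoxybenzyl)oxy]-2-methylbut-1-en-1-yl]lithium (not isolated) | C[C@H](OCc1ccc(OC)cc1)/C(C)=C\[Li] | intermediate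
16 | lithium bis[(S,Z)-3-[(4-methoxybenzyl)oxy]-2-methylbut-1-en-1-yl]cuprate, R2CuLi (not isolated) | [Li+].C[C@H](OCc1ccc(OC)cc1)/C(C)=C\[Cu-]/C=C(/C)[C@H](C)OCc1ccc(OC)cc1 | intermediate
17 | (4R,5S)-5-{(R)-3-[(4-methoxybenzyl)oxy]-2-methyl-2-[(triethylsilyl)oxy]propyl}-4-[(S,Z)-4-[(4-methoxybenzyl)oxy]-3-methylpent-2-enoyl]dihydrofuran-2(3H)-one | O=C1C[C@@H](C(=O)/C=C(/C)[C@H](C)OCc2ccc(OC)cc2)[C@H](C[C@@](C)(O[Si](CC)(CC)CC)COCc2ccc(OC)cc2)O1 | intermediate
18 | (4S,5S)-4-[(1S,2Z,4S)-1-hydroxy-4-[(4-methoxybenzyl)oxy]-3-methylpent-2-en-1-yl]-5-{(R)-3-[(4-methoxybenzyl)oxy]-2-methyl-2-[(triethylsilyl)oxy]propyl}dihydrofuran-2(3H)-one | O=C1C[C@@H]([C@@H](O)/C=C(/C)[C@H](C)OCc2ccc(OC)cc2)[C@H](C[C@@](C)(O[Si](CC)(CC)CC)COCc2ccc(OC)cc2)O1 | intermediate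
19 | (4R,5S)-4-[(1S,2Z,4S)-4-[(4-methoxybenzyl)oxy]-3-methyl-1-[(triisopropylsilyl)oxy]pent-2-en-1-yl]-5-{(R)-3-[(4-methoxybenzyl)oxy]-2-methyl-2-[(triethylsilyl)oxy]propyl}dihydrofuran-2(3H)-one | O=C1C[C@@H]([C@@H](O[Si](C(C)C)(C(C)C)C(C)C)/C=C(/C)[C@H](C)OCc2ccc(OC)cc2)[C@H](C[C@@](C)(O[Si](CC)(CC)CC)COCc2ccc(OC)cc2)O1 | intermediate
20 | 3-[(dimethylamino)methyl] derivative of 19 (Mannich base, C11 epimers, not isolated) | CN(C)CC1C(=O)O[C@@H](C[C@@](C)(O[Si](CC)(CC)CC)COCc2ccc(OC)cc2)[C@@H]1[C@@H](O[Si](C(C)C)(C(C)C)C(C)C)/C=C(/C)[C@H](C)OCc2ccc(OC)cc2 | intermediate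
21 | 3-[(trimethylammonio)methyl] derivative of 19, iodide (not isolated) | C[N+](C)(C)CC1C(=O)O[C@@H](C[C@@](C)(O[Si](CC)(CC)CC)COCc2ccc(OC)cc2)[C@@H]1[C@@H](O[Si](C(C)C)(C(C)C)C(C)C)/C=C(/C)[C@H](C)OCc2ccc(OC)cc2.[I-] | intermediate
22 | (4R,5S)-4-[(1S,2Z,4S)-4-[(4-methoxybenzyl)oxy]-3-methyl-1-[(triisopropylsilyl)oxy]pent-2-en-1-yl]-5-{(R)-3-[(4-methoxybenzyl)oxy]-2-methyl-2-[(triethylsilyl)oxy]propyl}-3-methylidenedihydrofuran-2(3H)-one | C=C1C(=O)O[C@@H](C[C@@](C)(O[Si](CC)(CC)CC)COCc2ccc(OC)cc2)[C@@H]1[C@@H](O[Si](C(C)C)(C(C)C)C(C)C)/C=C(/C)[C@H](C)OCc2ccc(OC)cc2 | intermediate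
23 | (4R,5S)-4-[(1S,2Z,4S)-4-hydroxy-3-methyl-1-[(triisopropylsilyl)oxy]pent-2-en-1-yl]-5-{(R)-3-hydroxy-2-methyl-2-[(triethylsilyl)oxy]propyl}-3-methylidenedihydrofuran-2(3H)-one | C=C1C(=O)O[C@@H](C[C@@](C)(O[Si](CC)(CC)CC)CO)[C@@H]1[C@@H](O[Si](C(C)C)(C(C)C)C(C)C)/C=C(/C)[C@H](C)O | intermediate
24 | (R)-2-methyl-3-{(2S,3R)-4-methylidene-3-[(1S,2Z)-3-methyl-4-oxo-1-[(triisopropylsilyl)oxy]pent-2-en-1-yl]-5-oxotetrahydrofuran-2-yl}-2-[(triethylsilyl)oxy]propanal | C=C1C(=O)O[C@@H](C[C@@](C)(O[Si](CC)(CC)CC)C=O)[C@@H]1[C@@H](O[Si](C(C)C)(C(C)C)C(C)C)/C=C(/C)C(C)=O | intermediate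
25 | (4Z,6S,7R,8S,10R)-1-hydroxy-3-oxo-10-[(triethylsilyl)oxy]-6-[(triisopropylsilyl)oxy]germacra-4,11(13)-dien-12,8-olide (C1 epimers) | C=C1C(=O)O[C@H]2C[C@@](C)(O[Si](CC)(CC)CC)C(O)CC(=O)/C(C)=C\[C@H](O[Si](C(C)C)(C(C)C)C(C)C)[C@H]12 | intermediate
26 | (4Z,6S,7R,8S,10R)-1,3-dioxo-10-[(triethylsilyl)oxy]-6-[(triisopropylsilyl)oxy]germacra-4,11(13)-dien-12,8-olide | C=C1C(=O)O[C@H]2C[C@@](C)(O[Si](CC)(CC)CC)C(=O)CC(=O)/C(C)=C\[C@H](O[Si](C(C)C)(C(C)C)C(C)C)[C@H]12 | intermediate
27 | (4Z,6S,7R,8S,10R)-10-hydroxy-1,3-dioxo-6-[(triisopropylsilyl)oxy]germacra-4,11(13)-dien-12,8-olide (key-step precursor) | C=C1C(=O)O[C@H]2C[C@@](C)(O)C(=O)CC(=O)/C(C)=C\[C@H](O[Si](C(C)C)(C(C)C)C(C)C)[C@H]12 | intermediate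
28 | (4Z,6S,7R,8S,10R)-3,10-epoxy-1-oxo-6-[(triisopropylsilyl)oxy]germacra-2,4,11(13)-trien-12,8-olide (key-step product) | C=C1C(=O)O[C@H]2C[C@@]3(C)OC(=CC3=O)/C(C)=C\[C@H](O[Si](C(C)C)(C(C)C)C(C)C)[C@H]12 | intermediate
29 | (4Z,6S,7S,8S,10R)-3,10-epoxy-6-hydroxy-1-oxogermacra-2,4,11(13)-trien-12,8-olide | C=C1C(=O)O[C@H]2C[C@@]3(C)OC(=CC3=O)/C(C)=C\[C@H](O)[C@H]12 | intermediate
30 | angelic acid, (Z)-2-methylbut-2-enoic acid | C/C=C(/C)C(=O)O | starting material
31 | (Z)-2-methylbut-2-en-1-ol | C/C=C(/C)CO | intermediate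
32 | [(2S,3R)-2,3-dimethyloxiran-2-yl]methanol | OC[C@]1(C)O[C@@H]1C | intermediate
33 | (2R,3R)-2,3-dimethyloxirane-2-carboxylic acid | OC(=O)[C@]1(C)O[C@@H]1C | intermediate
34 | (2R,3R)-2,3-dimethyloxirane-2-carboxylic 2,4,6-trichlorobenzoic anhydride (not isolated) | O=C(OC(=O)[C@]1(C)O[C@@H]1C)c1c(Cl)cc(Cl)cc1Cl | intermediate
35 | CNP0258430.3, (4Z,6S,7R,8S,10R)-6-{[(2R,3R)-2,3-dimethyloxirane-2-carbonyl]oxy}-3,10-epoxy-1-oxogermacra-2,4,11(13)-trien-12,8-olide | C=C1C(=O)O[C@H]2C[C@@]3(C)OC(=CC3=O)/C(C)=C\[C@H](OC(=O)[C@]3(C)O[C@@H]3C)[C@H]12 | target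

## Step count and risks

Total step count: 24. Longest linear sequence: 18 steps (steps 1–4, 6, 7, 10–20, 24, from (S)-2-methylglycidol).

Steps most likely to fail:

1. Step 16 (ring closure by aldol). Closure of the ten-membered ring may be slower than intermolecular aldol addition between two molecules, or the amine may isomerise the Z-enone before enolisation, so that oligomers or E-configured material that cannot close would form. The fallback generates the enolate reductively next to the aldehyde (Reformatsky-type closure with SmI2, an established way to close medium rings by aldol addition); it sets out from 23 and comes back at 25. MnO2 in CH2Cl2 should oxidise only the allylic C3 alcohol of 23 to hydroxy enone F1. LiN(SiMe3)2/Me3SiCl at −78 °C converts it into bis(trimethylsilyl) dienol ether F2, which N-bromosuccinimide and a mildly acidic work-up turn into bromomethyl ketone F3. Dess–Martin oxidation gives bromo keto aldehyde F4. Slow addition of F4 to SmI2 in THF at −78 °C reduces the C–Br bond to the samarium enolate, which adds to the C1 aldehyde to give 25.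

2. Step 19 (transannular cyclodehydration). Dehydration may stop at the transannular hemiketal, and stronger acid or heat would begin to cleave the C6 silyl ether or ionise the allylic C6–O bond. The fallback dehydrates under base by treating the hemiketal as the β-hydroxy ketone it is; it sets out from 27 and comes back at 28. Compound 27 is equilibrated (trace Et3N, CH2Cl2) to transannular hemiketal F5. MsCl/Et3N at −20 to 0 °C gives hemiketal mesylate F6, which loses methanesulfonate by E1cB through the C1 enolate (the standard aldol-dehydration sequence) to give 28.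

3. Step 11 (reduction of the C6 ketone). The two ring carbons on C7 differ only moderately in size, so hydride delivery may show poor facial selectivity, and conjugate reduction could compete. The fallback forms C6 by carbon–carbon coupling under reagent control; it sets out from 11 and comes back at 18, bypassing steps 10 and 11. Fukuyama reduction of thioester 11 (Et3SiH, Pd/C, acetone) gives lactone aldehyde F7. An asymmetric Nozaki–Hiyama–Kishi coupling of F7 with iodide 14 (CrCl2, NiCl2 as catalyst, a chiral sulfonamide ligand chosen for the 6S carbinol, MeCN) gives 18.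

Further compounds
F1 | step 16 | (4R,5S)-5-{(R)-3-hydroxy-2-methyl-2-[(triethylsilyl)oxy]propyl}-3-methylidene-4-[(1S,2Z)-3-methyl-4-oxo-1-[(triisopropylsilyl)oxy]pent-2-en-1-yl]dihydrofuran-2(3H)-one (hydroxy enone) | C=C1C(=O)O[C@@H](C[C@@](C)(O[Si](CC)(CC)CC)CO)[C@@H]1[C@@H](O[Si](C(C)C)(C(C)C)C(C)C)/C=C(/C)C(C)=O
F2 | step 16 | bis(trimethylsilyl) derivative of F1 (C1 trimethylsilyl ether, C3 trimethylsilyl dienol ether) | C=C1C(=O)O[C@@H](C[C@@](C)(O[Si](CC)(CC)CC)CO[Si](C)(C)C)[C@@H]1[C@@H](O[Si](C(C)C)(C(C)C)C(C)C)/C=C(/C)C(=C)O[Si](C)(C)C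
F3 | step 16 | bromomethyl ketone (C2 bromide, C1 alcohol) | C=C1C(=O)O[C@@H](C[C@@](C)(O[Si](CC)(CC)CC)CO)[C@@H]1[C@@H](O[Si](C(C)C)(C(C)C)C(C)C)/C=C(/C)C(=O)CBr
F4 | step 16 | bromo keto aldehyde (C2 bromide, C1 aldehyde) | C=C1C(=O)O[C@@H](C[C@@](C)(O[Si](CC)(CC)CC)C=O)[C@@H]1[C@@H](O[Si](C(C)C)(C(C)C)C(C)C)/C=C(/C)C(=O)CBr
F5 | step 19 | transannular hemiketal of 27 (C10–O–C3 bond, C3 hydroxyl, C3 epimers) | C=C1C(=O)O[C@H]2C[C@@]3(C)OC(O)(CC3=O)/C(C)=C\[C@H](O[Si](C(C)C)(C(C)C)C(C)C)[C@H]12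
F6 | step 19 | C3 methanesulfonate of hemiketal F5 | C=C1C(=O)O[C@H]2C[C@@]3(C)OC(OS(C)(=O)=O)(CC3=O)/C(C)=C\[C@H](O[Si](C(C)C)(C(C)C)C(C)C)[C@H]12
F7 | step 11 | (2S,3R)-2-{(R)-3-[(4-methoxybenzyl)oxy]-2-methyl-2-[(triethylsilyl)oxy]propyl}-5-oxotetrahydrofuran-3-carbaldehyde | O=C1C[C@@H](C=O)[C@H](C[C@@](C)(O[Si](CC)(CC)CC)COCc2ccc(OC)cc2)O1
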